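# Target: proposed total synthesis from (−)-shikimic acid

**Retrosynthetic overview**
1. The orsellinate ester is put on the C8 alcohol late (Shiina acylation). The phenol TBS groups and the TMSE ester come off in one fluoride step.
2. The pyran ring is formed last, by 6-endo oxa-1,6-addition of the C1 alcohol onto an enynone. The enynone comes from IBX dehydrogenation and a Sonogashira coupling of a terminal alkyne on the cyclohexane.
3. The carbocycle is the shikimate ring itself. The C8a–C1 bond forms by photochemical silylmethyl radical cyclization syn to O3. C7 is set by MeMgBr addition anti to the fused tether ring. C8 is set by photochemical epimerization of C3 to the trans isomer. The ester carbon becomes the alkyne (C4≡C3).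
4. Ring order: the shikimate carbocycle is already present, the temporary oxasilolane is formed in Step 3 and opened in Step 8, and the pyran is closed last.

**Assumptions**
- The allylic 3-OH of methyl shikimate is the most reactive OH toward the small silyl chloride, and any O4/O5 silyl isomers are separated by chromatography.
- The shikimate C1 stereocentre (target C4a) is left undefined until IBX dehydrogenation destroys it in Step 15.

## Route

**Step 1**
Reactants: 1, (−)-shikimic acid
Product: 2, methyl shikimate
Conditions: MeOH, cat. H2SO4, reflux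
Reagents that add atoms: methanol, CO
Why: Fischer esterification; the stereocentres are untouched.

**Step 2**
Reactants: 2
Product: 3, the 3-O-(bromomethyl)dimethylsilyl ether
Conditions: BrCH2SiMe2Cl (1.1 equiv), imidazole, DMF, 0 °C
Reagents that add atoms: (bromomethyl)chlorodimethylsilane, C[Si](C)(CBr)Cl
Why: Silylation at the allylic 3-OH installs the Nishiyama–Stork radical tether and also protects O3 through the next steps.

**Step 3**
Reactants: 3
Product: 4, the cis-fused oxasilolane, with the new C8a–C1 bond (CH2–Si) and C4a–H epimeric
Conditions: (TMS)3SiH (1.3 equiv), fac-Ir(ppy)3 (1 mol %), MeCN (5 mM), blue LEDs, 25 °C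
Reagents that add atoms: none (H only)
Why: A silyl radical abstracts Br (halogen-atom transfer), and the nucleophilic α-silylmethyl radical undergoes 5-exo Giese-type cyclization onto C2 of the acrylate; the tether can only reach the face bearing O3, so CH2 is delivered syn to O3 (this sets C8a), and the α-ester radical is then reduced by the silane.

**Step 4**
Reactants: 4
Product: 5, the aldehyde
Conditions: DIBAL-H (4 equiv), CH2Cl2, −78 °C
Reagents that add atoms: none (H only)
Why: Partial DIBAL reduction of the saturated methyl ester; extra hydride equivalents cover the two free OH groups, and the cyclic silyl ether survives at −78 °C.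

**Step 5**
Reactants: 5
Product: 6, the terminal alkyne (this is C4≡C3)
Conditions: Bestmann–Ohira reagent (1.5 equiv), K2CO3, MeOH, 0→25 °C
Reagents that add atoms: dimethyl (1-diazo-2-oxopropyl)phosphonate, COP(=O)(OC)C(=[N+]=[N-])C(C)=O (adds the terminal alkyne carbon)
Why: Ohira–Bestmann homologation; epimerization at the α-carbon is irrelevant because C4a is later made sp2.

**Step 6**
Reactants: 6
Product: 7, the 4,5-diketone (as its diosphenol)
Conditions: (COCl)2, DMSO, Et3N, CH2Cl2, −78→0 °C
Reagents that add atoms: none
Why: Swern oxidation of the trans-4,5-diol gives the α-dione, which enolizes toward C6 and so masks the C5 ketone as an enolate for the next step.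

**Step 7**
Reactants: 7
Product: 8, the α-ketol (C7 tertiary carbinol, C6 ketone)
Conditions: MeMgBr (4 equiv), THF, −78→0 °C, then aq. NH4Cl
Reagents that add atoms: methylmagnesium bromide, C[Mg]Br
Why: Grignard 1,2-addition to the only free carbonyl (C4) proceeds from the face anti to the cis-fused oxasilolane, which blocks the top face; this sets C7, and the first equivalents are consumed by the alkyne C–H and the diosphenol OH.

**Step 8**
Reactants: 8
Product: 9, the C1/C3 diol (CH2OH on C8a, free C3–OH, tertiary C4–OH, C5 ketone)
Conditions: 30% H2O2, KF, KHCO3, THF/MeOH, 25 °C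
Reagents that add atoms: hydrogen peroxide, OO
Why: Tamao–Fleming oxidation converts the Si–CH2 bond to CH2–OH with retention and cleaves the Si–O3 bond; the alkyne and the ketone are inert under these buffered conditions.

**Step 9**
Reactants: 9
Product: 10, the primary TES ether
Conditions: TESCl (1.1 equiv), imidazole, DMF, 0 °C
Reagents that add atoms: chlorotriethylsilane, CC[Si](Cl)(CC)CC
Why: The primary OH is silylated selectively over the secondary and tertiary alcohols, leaving C3–OH as the only secondary carbinol.

**Step 10**
Reactants: 10
Product: 11, the C3 epimer (C3–O trans to the C2–CH2OTES; this is target C8)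
Conditions: TBADT (2 mol %), (i-Pr)3SiSH (10 mol %), MeCN, 390 nm LEDs, 25 °C, 24 h
Reagents that add atoms: none
Why: Proposed new method: decatungstate abstracts the hydridic α-hydroxy C3–H (HAT), and the planar α-hydroxy radical is quenched by H-atom transfer from the thiol. Repeated HAT/back-HAT funnels the cis isomer to the thermodynamically favoured trans-diequatorial isomer, because C3–OH/C2-substituent cis relationships are less stable. The closest known reaction is photochemical HAT/thiol epimerization of carbinol stereocentres in diols and sugars; it has not been shown on a neopentyl-type carbinol flanking a quaternary tertiary alcohol in a carbocycle. The TES ether, alkyne and ketone are inert, and the tertiary C4 carbinol has no α-H.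

**Step 11**
Reactants: 12, orsellinic acid
Product: 13, 2,4-bis(TBSO)-6-methylbenzoic acid
Conditions: TBSCl (3.3 equiv), imidazole, DMF, 25 °C; then K2CO3, MeOH/H2O
Reagents that add atoms: tert-butyldimethylsilyl chloride, CC(C)(C)[Si](C)(C)Cl
Why: Both phenols are silylated, and the transient silyl ester is hydrolysed in the basic work-up.

**Step 12**
Reactants: 11 and 13
Product: 14, the C3 orsellinate ester
Conditions: MNBA (1.5 equiv), DMAP (0.3 equiv), Et3N, CH2Cl2, 40 °C
Reagents that add atoms: none (acid 13 is a reactant)
Why: Shiina mixed-anhydride esterification acylates the hindered secondary alcohol with retention (this is target C8), and the tertiary alcohol does not react.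

**Step 13**
Reactants: 15, (E)-3-iodoacrylic acid
Product: 16, 2-(trimethylsilyl)ethyl (E)-3-iodoacrylate
Conditions: 2-(trimethylsilyl)ethanol, EDC·HCl, DMAP, CH2Cl2, 0→25 °C
Reagents that add atoms: 2-(trimethylsilyl)ethanol, C[Si](C)(C)CCO
Why: Steglich esterification gives a fluoride-labile acid protecting group that is compatible with the Pd steps.

**Step 14**
Reactants: 14 and 16
Product: 17, the enynoate
Conditions: Pd(PPh3)4 (5 mol %), CuI (10 mol %), i-Pr2NH, THF, 25 °C
Reagents that add atoms: none (16 is a reactant)
Why: Sonogashira coupling with retention of alkene geometry gives the (E)-enynoate; the ketone, esters and silyl groups are inert, and there is no enone yet, so no base-labile γ-H.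

**Step 15**
Reactants: 17
Product: 18, the enynone (C4a=C5 conjugated with the C6 ketone)
Conditions: IBX (3 equiv), DMSO, 65 °C
Reagents that add atoms: none
Why: Nicolaou IBX dehydrogenation of the ketone through its only enolizable side (C5) gives the cross-conjugated dienone and erases the C4a stereocentre; the primary alcohol (TES) and C8 (ester) are protected, and the tertiary OH is inert.

**Step 16**
Reactants: 18
Product: 19, the free primary alcohol
Conditions: PPTS (0.2 equiv), MeOH/CH2Cl2, 25 °C
Reagents that add atoms: none
Why: Mild acidic methanolysis removes only the primary TES ether; the aryl TBS ethers and the TMSE ester survive, and no base is used (the β-acyloxy/γ-acidic C8a–H motif is now present).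

**Step 17**
Reactants: 19
Product: 20, the protected target (pyran ring formed)
Conditions: PPh3 (0.2 equiv), CH2Cl2 (10 mM), 25 °C
Reagents that add atoms: none
Why: 6-endo oxa-1,6-addition (phosphine-catalysed hydroalkoxylation): the alkyne carbon C3 is the δ-electrophile of the enynone, so the C1 alcohol closes the six-membered ring at C3, and protonation at C4 gives the cross-conjugated O2–C3=C4–C4a=C5–C6=O push–pull system with the (E)-acrylate on C3.

**Step 18**
Reactants: 20
Product: 21, the target
Conditions: TBAF (3.5 equiv), AcOH (3.5 equiv), THF, 0 °C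
Reagents that add atoms: none
Why: Buffered fluoride removes both aryl TBS groups and the TMSE ester by fluoride-induced β-elimination, releasing the free acid under conditions mild enough for the acyloxy/γ-H motif.

## Compound list

| # | Name | SMILES | Role |
|---|---|---|---|
| 1 | (−)-shikimic acid | `OC(=O)C1=C[C@@H](O)[C@@H](O)[C@H](O)C1` | starting material |
| 2 | methyl shikimate | `COC(=O)C1=C[C@@H](O)[C@@H](O)[C@H](O)C1` | intermediate |
| 3 | 3-O-(bromomethyl)dimethylsilyl ether | `COC(=O)C1=C[C@@H](O[Si](C)(C)CBr)[C@@H](O)[C@H](O)C1` | intermediate |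
| 4 | cis-fused oxasilolane ester (C1 epimeric) | `COC(=O)C1C[C@@H](O)[C@H](O)[C@@H]2O[Si](C)(C)C[C@H]12` | intermediate |
| 5 | aldehyde | `O=CC1C[C@@H](O)[C@H](O)[C@@H]2O[Si](C)(C)C[C@H]12` | intermediate |
| 6 | terminal alkyne | `C#CC1C[C@@H](O)[C@H](O)[C@@H]2O[Si](C)(C)C[C@H]12` | intermediate |
| 7 | 4,5-diketone | `C#CC1CC(=O)C(=O)[C@@H]2O[Si](C)(C)C[C@H]12` | intermediate |
| 8 | α-ketol (C7 set) | `C#CC1CC(=O)[C@](C)(O)[C@@H]2O[Si](C)(C)C[C@H]12` | intermediate |
| 9 | diol after Tamao–Fleming | `C#CC1CC(=O)[C@](C)(O)[C@H](O)[C@@H]1CO` | intermediate |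
| 10 | primary TES ether | `C#CC1CC(=O)[C@](C)(O)[C@H](O)[C@@H]1CO[Si](CC)(CC)CC` | intermediate |
| 11 | C3 epimer (trans) | `C#CC1CC(=O)[C@](C)(O)[C@@H](O)[C@@H]1CO[Si](CC)(CC)CC` | intermediate |
| 12 | orsellinic acid | `Cc1cc(O)cc(O)c1C(=O)O` | starting material |
| 13 | 2,4-bis(TBSO)-6-methylbenzoic acid | `Cc1cc(O[Si](C)(C)C(C)(C)C)cc(O[Si](C)(C)C(C)(C)C)c1C(=O)O` | intermediate |
| 14 | C3 orsellinate ester | `C#CC1CC(=O)[C@](C)(O)[C@@H](OC(=O)c2c(C)cc(O[Si](C)(C)C(C)(C)C)cc2O[Si](C)(C)C(C)(C)C)[C@@H]1CO[Si](CC)(CC)CC` | intermediate |
| 15 | (E)-3-iodoacrylic acid | `OC(=O)/C=C/I` | starting material |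
| 16 | TMSE (E)-3-iodoacrylate | `C[Si](C)(C)CCOC(=O)/C=C/I` | intermediate |
| 17 | enynoate | `C[Si](C)(C)CCOC(=O)/C=C/C#CC1CC(=O)[C@](C)(O)[C@@H](OC(=O)c2c(C)cc(O[Si](C)(C)C(C)(C)C)cc2O[Si](C)(C)C(C)(C)C)[C@@H]1CO[Si](CC)(CC)CC` | intermediate |
| 18 | enynone | `C[Si](C)(C)CCOC(=O)/C=C/C#CC1=CC(=O)[C@](C)(O)[C@@H](OC(=O)c2c(C)cc(O[Si](C)(C)C(C)(C)C)cc2O[Si](C)(C)C(C)(C)C)[C@@H]1CO[Si](CC)(CC)CC` | intermediate |
| 19 | primary alcohol | `C[Si](C)(C)CCOC(=O)/C=C/C#CC1=CC(=O)[C@](C)(O)[C@@H](OC(=O)c2c(C)cc(O[Si](C)(C)C(C)(C)C)cc2O[Si](C)(C)C(C)(C)C)[C@@H]1CO` | intermediate |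
| 20 | protected target | `O=C(c3c(C)cc(O[Si](C)(C)C(C)(C)C)cc3O[Si](C)(C)C(C)(C)C)O[C@H]1[C@@H]2COC(/C=C/C(=O)OCC[Si](C)(C)C)=CC2=CC(=O)[C@]1(C)O` | intermediate |
| 21 | target | `Cc1cc(O)cc(O)c1C(=O)O[C@H]1[C@@H]2COC(/C=C/C(=O)O)=CC2=CC(=O)[C@]1(C)O` | target |

**Total steps:** 18 (including the two small side-chain and acid preparations, Steps 11 and 13).
**Longest linear sequence:** 16 steps from 1 (Steps 1–10, 12, 14–18).

## Three steps most likely to fail
1. **Step 10, photochemical C3 epimerization (the proposed new step).** The HAT site selectivity or the thermodynamic ratio may be poor.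
   - Fallback (known chemistry, different approach): invert and acylate in one step by Mitsunobu on TES ether 10 (PPh3, DIAD, acid 13). If the neopentyl-type SN2 fails, oxidize C3–OH, reduce both ketones with NaBH4 so the hydride enters anti to the axial Me, and selectively re-oxidize the less hindered C5–OH.
2. **Step 7, diastereoselective MeMgBr addition.** Facial selectivity, or competing Si–O attack by the Grignard, could erode C7 control.
   - Fallback: protect C5–OH as TBS, oxidize only C4–OH, and add MeTi(OiPr)3 to the mono-ketone, still anti to the tether ring.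
3. **Step 17, 6-endo oxa-1,6-addition.** The enoate also activates C4 (5-exo), and the β-acyloxy/γ-acidic C8a–H can undergo E1cB.
   - Fallback: cyclize the terminal enynone (before the Sonogashira coupling) with Ph3PAuNTf2 (6-endo hydroalkoxylation) to the 3-H pyran, then install the acrylate by Pd-catalysed oxidative Heck olefination of the cyclic enol ether.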